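**Plan**

- Feature: the target is a C3–C3′ (cinnamate 8–8′) dimer of two 4-(4-hydroxyphenyl)chroman-2-ones. Each C4 is bonded to C4a of a phloroglucinol-type ring that also carries the lactone oxygen. Ring B differs from ring A only by the hydroxyls at C6′ and C8′, and with (3R,4S,3′S,4′R) the shared skeleton is meso.
- Cuts: first C6′–O and C8′–O, then C3–C3′ together with C4–C4a and C4′–C4a′, giving two molecules of one aryl 4-hydroxycinnamate; last the ester C–O bond. Two tert-butyl groups flank the cinnamate OH to steer the coupling.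
- Forward: esterification; one-step oxidative C8–C8′ coupling with double Friedel–Crafts closure of both lactone rings; removal of the tert-butyl groups and O-methylation; opening of one lactone, oxygenation of its freed phenol ring at C8′ then C6′, reclosure and O-methylation; inversion of C3 and C3′; cleavage of all eight methyl ethers.
- Stereochemistry: the unlike C4/C4′ pair comes from the meso bis(quinone methide) and anti ring closure. The absolute sense comes from opening the meso bis-lactone with (S)-1-phenylethylamine and separating the two diastereomers. C3 and C3′, each cis to its 4-aryl group, are set in step 10 by kinetic protonation of the bis-enolate and are carried through a final deprotection that uses no base.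

Key step: step 2

Remark: 1 and 2 are taken as catalogue compounds. The 3,4-trans lactone is assumed to be the more stable one on these 5-alkoxy-4-aryl rings, so all compounds before step 10 are drawn trans,trans and any C3/C3′ epimers converge in step 10.

**Route**

Step 1
Reactants: 1 (E)-3-(3,5-di-tert-butyl-4-hydroxyphenyl)prop-2-enoic acid; 2 3,5-dimethoxyphenol
Product: 3 3,5-dimethoxyphenyl (E)-3-(3,5-di-tert-butyl-4-hydroxyphenyl)prop-2-enoate
Conditions: N,N′-dicyclohexylcarbodiimide, 4-(dimethylamino)pyridine (cat.), CH2Cl2, 0 → 23 °C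
Reagents that add atoms: none
Why: Steglich esterification; the 4-OH of 1 is flanked by two tert-butyl groups and is not acylated, so the acid couples with the unhindered phenol 2 without protection.

Step 2
Reactants: 3 (two molecules)
Product: 5 meso-(3S,4S,3′R,4′R)-4,4′-bis(3,5-di-tert-butyl-4-hydroxyphenyl)-5,5′,7,7′-tetramethoxy-[3,3′-bichromane]-2,2′-dione, via bis(quinone methide) 4 (not isolated)
Conditions: Ag2O, CH2Cl2, 23 °C, argon, dark; filter through Celite; BF3·OEt2, CH2Cl2 (dilute), −78 → −30 °C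
Reagents that add atoms: none
Why: Proposed new method: Ag2O oxidises the hindered phenol of 3 to a phenoxyl radical whose spin can be used only at C8, because the two tert-butyl groups block both ortho carbons and shield the oxygen, so two radicals join C8 to C8′ (the future C3–C3′ bond) and give the bis(p-quinone methide) 4; BF3·OEt2 then turns each methide into a 4-oxybenzyl cation that is attacked by the ortho carbon of its own 3,5-dimethoxyphenyl ester, forming C4–C4a and C4′–C4a′, and loss of a proton rearomatises both rings. The closest known reactions are the one-electron 8–8′ dimerisation of 2,6-di-tert-butyl-4-alkenylphenols to isolable bis(quinone methides), the BF3-induced intramolecular Friedel–Crafts alkylations of such methides, and the acid-mediated cyclisation of aryl cinnamates to 4-aryl-3,4-dihydrocoumarins; their union on an aryl cinnamate has not been shown. Each lactone ring closes by 6-exo-trig attack of the arene on the exocyclic methide carbon, the only feasible mode because the para carbon of the ester ring cannot reach and attack on the other methide would need a seven-membered ring. C3 and C3′ arise in the radical coupling without control, so meso and racemic 4 are both expected, whereas C4 and C4′ arise in the ring closures, where A1,3 strain holds H3 in the plane of the methide and the arene adds to the face opposite to the other half of the molecule, giving the 3,4-trans relationship in each ring. The step needs 8–8′ rather than 8–5′ or 8–O–4′ coupling, which the tert-butyl groups secure (the parent 4-hydroxycinnamate would not), and the unlike pairing of C4 and C4′, which only meso-4 delivers, so the C2-symmetric bis-lactone from racemic 4 is to be removed by crystallisation or chromatography. The trans C3 and C3′ centres formed here are provisional and are inverted in step 10.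

Step 3
Reactants: 5
Product: 6 meso-(3S,4S,3′R,4′R)-4,4′-bis(4-hydroxyphenyl)-5,5′,7,7′-tetramethoxy-[3,3′-bichromane]-2,2′-dione
Conditions: AlCl3, toluene/CH3NO2, 50 °C
Reagents that add atoms: none
Why: Retro-Friedel–Crafts de-tert-butylation, in which ipso protonation passes the four tert-butyl groups to toluene; aryl lactones and methyl ethers should survive, and any stray O-demethylation is repaired in step 4.

Step 4
Reactants: 6
Product: 7 meso-(3S,4S,3′R,4′R)-5,5′,7,7′-tetramethoxy-4,4′-bis(4-methoxyphenyl)-[3,3′-bichromane]-2,2′-dione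
Conditions: CH3I, K2CO3, acetone, 40 °C
Reagents that add atoms: iodomethane, CI
Why: Williamson etherification of the two unhindered phenols masks them before the oxidations of steps 6 and 7; the carbonate can at most equilibrate C3/C3′, which are reset later.

Step 5
Reactants: 7
Product: 8 (2R,3R)-2-[(3S,4S)-5,7-dimethoxy-4-(4-methoxyphenyl)-2-oxochroman-3-yl]-3-(2-hydroxy-4,6-dimethoxyphenyl)-3-(4-methoxyphenyl)-N-[(1S)-1-phenylethyl]propanamide
Conditions: (S)-1-phenylethylamine (1 equiv), THF, 45 °C; chromatographic separation of the two diastereomers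
Reagents that add atoms: (S)-1-phenylethylamine, C[C@H](N)c1ccccc1
Why: Aminolysis of a 3,4-dihydrocoumarin (an aryl ester) by a primary amine is a standard ring opening and is too weakly basic to epimerise C3; the two enantiotopic lactones give diastereomeric amides, the one from opening the 4R lactone (8) is isolated and the other is returned to 7 by acid lactonisation, so the absolute configuration is fixed here without forming a new stereocentre.

Step 6
Reactants: 8
Product: 9 (2R,3R)-2-[(3S,4S)-5,7-dimethoxy-4-(4-methoxyphenyl)-2-oxochroman-3-yl]-3-(2,4-dimethoxy-5,6-dioxocyclohexa-1,3-dien-1-yl)-3-(4-methoxyphenyl)-N-[(1S)-1-phenylethyl]propanamide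
Conditions: 2-iodoxybenzoic acid, DMF, 23 °C
Reagents that add atoms: 2-iodoxybenzoic acid, O=C1OI(=O)(O)c2ccccc12
Why: Regioselective ortho-oxygenation of an electron-rich phenol to an o-quinone by pentavalent iodine (oxygen is delivered within the aryloxy-iodine intermediate to the only free ortho carbon, C8′); no other ring carries a free OH, so only ring B reacts.

Step 7
Reactants: 9
Product: 10 (2R,3R)-2-[(3S,4S)-5,7-dimethoxy-4-(4-methoxyphenyl)-2-oxochroman-3-yl]-3-(4-methoxyphenyl)-N-[(1S)-1-phenylethyl]-3-(2,3,5-triacetoxy-4,6-dimethoxyphenyl)propanamide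
Conditions: Ac2O, H2SO4 (cat.), 0 → 23 °C
Reagents that add atoms: acetic anhydride, CC(=O)OC(C)=O
Why: Thiele–Winter acetoxylation: acid-promoted 1,4-addition of acetate to C6′, the only unsubstituted ring carbon and β to the C8′ carbonyl, followed by enolisation and acetylation gives the aromatic triacetate; methyl ethers, lactone and amide tolerate the medium.

Step 8
Reactants: 10
Product: 12 (3S,4S)-3-[(3R,4R)-6,8-dihydroxy-5,7-dimethoxy-4-(4-methoxyphenyl)-2-oxochroman-3-yl]-5,7-dimethoxy-4-(4-methoxyphenyl)chroman-2-one, via triol amide 11 (not isolated)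
Conditions: HCl, MeOH, 40 °C, argon; evaporate; p-toluenesulfonic acid monohydrate, toluene, 90 °C
Reagents that add atoms: none
Why: Acid-catalysed methanolysis removes the three aryl acetates, and the C8a′ phenol, the only hydroxyl able to close a six-membered ring, then displaces the protonated amine in a phenol-assisted acidolysis of the amide (lactonisation) helped by the buttressing 5′-methoxy and 4′-aryl groups; ring A recloses under the same conditions should it open.

Step 9
Reactants: 12
Product: 13 (3S,4S)-5,7-dimethoxy-4-(4-methoxyphenyl)-3-[(3R,4R)-5,6,7,8-tetramethoxy-4-(4-methoxyphenyl)-2-oxochroman-3-yl]chroman-2-one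
Conditions: CH3I, K2CO3, acetone, 40 °C, argon
Reagents that add atoms: iodomethane, CI
Why: Williamson etherification of the two ring-B phenols gives a substrate without acidic OH for the enolate step and puts the same ether on all eight oxygens, so one reagent can free them at the end.

Step 10
Reactants: 13
Product: 15 (3R,4S)-5,7-dimethoxy-4-(4-methoxyphenyl)-3-[(3S,4R)-5,6,7,8-tetramethoxy-4-(4-methoxyphenyl)-2-oxochroman-3-yl]chroman-2-one, via dilithium bis-enolate 14 (not isolated)
Conditions: LiN(iPr)2 (3 equiv), THF, −78 °C; AcOH in THF, −78 °C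
Reagents that add atoms: none
Why: Kinetic protonation of lactone enolates: LiN(iPr)2 forms the succinate-type bis-enolate and each enolate carbon takes its proton on the face opposite to the pseudo-axial 4-aryl group of its own ring, which places the C3–C3′ bond cis to that aryl group and sets C3 (R) and C3′ (S).

Step 11
Reactants: 15
Product: 16 (3R,4S)-5,7-dihydroxy-4-(4-hydroxyphenyl)-3-[(3S,4R)-5,6,7,8-tetrahydroxy-4-(4-hydroxyphenyl)-2-oxochroman-3-yl]chroman-2-one (target)
Conditions: BBr3 (excess), CH2Cl2, −78 → 23 °C, argon; degassed H2O, 0 °C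
Reagents that add atoms: none
Why: Lewis-acid ether cleavage, in which BBr3 complexes each of the eight aryl methyl ethers and bromide attacks the methyl carbon, is standard for polyphenols and spares aryl lactones; no base is present, so the lactone α-carbons should not enolise and the cis C3/C3′ centres are kept, and a shift of either acyl group to its peri oxygen (O5 or O5′) would only regenerate the same lactone.

**Compound list**

1 | (E)-3-(3,5-di-tert-butyl-4-hydroxyphenyl)prop-2-enoic acid | OC(=O)/C=C/c1cc(C(C)(C)C)c(O)c(C(C)(C)C)c1 | starting material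
2 | 3,5-dimethoxyphenol | COc1cc(O)cc(OC)c1 | starting material
3 | 3,5-dimethoxyphenyl (E)-3-(3,5-di-tert-butyl-4-hydroxyphenyl)prop-2-enoate | O=C(/C=C/c1cc(C(C)(C)C)c(O)c(C(C)(C)C)c1)Oc1cc(OC)cc(OC)c1 | intermediate
4 | bis(3,5-dimethoxyphenyl) meso-(2R,3S)-2,3-bis[(3,5-di-tert-butyl-4-oxocyclohexa-2,5-dien-1-ylidene)methyl]butanedioate | O=C(Oc1cc(OC)cc(OC)c1)[C@@H](C=C1C=C(C(C)(C)C)C(=O)C(C(C)(C)C)=C1)[C@@H](C=C1C=C(C(C)(C)C)C(=O)C(C(C)(C)C)=C1)C(=O)Oc1cc(OC)cc(OC)c1 | intermediate
5 | meso-(3S,4S,3′R,4′R)-4,4′-bis(3,5-di-tert-butyl-4-hydroxyphenyl)-5,5′,7,7′-tetramethoxy-[3,3′-bichromane]-2,2′-dione | O=C1Oc2cc(OC)cc(OC)c2[C@H](c2cc(C(C)(C)C)c(O)c(C(C)(C)C)c2)[C@H]1[C@@H]1C(=O)Oc2cc(OC)cc(OC)c2[C@H]1c1cc(C(C)(C)C)c(O)c(C(C)(C)C)c1 | intermediate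
6 | meso-(3S,4S,3′R,4′R)-4,4′-bis(4-hydroxyphenyl)-5,5′,7,7′-tetramethoxy-[3,3′-bichromane]-2,2′-dione | O=C1Oc2cc(OC)cc(OC)c2[C@H](c2ccc(O)cc2)[C@H]1[C@@H]1C(=O)Oc2cc(OC)cc(OC)c2[C@H]1c1ccc(O)cc1 | intermediate
7 | meso-(3S,4S,3′R,4′R)-5,5′,7,7′-tetramethoxy-4,4′-bis(4-methoxyphenyl)-[3,3′-bichromane]-2,2′-dione | O=C1Oc2cc(OC)cc(OC)c2[C@H](c2ccc(OC)cc2)[C@H]1[C@@H]1C(=O)Oc2cc(OC)cc(OC)c2[C@H]1c1ccc(OC)cc1 | intermediate
8 | (2R,3R)-2-[(3S,4S)-5,7-dimethoxy-4-(4-methoxyphenyl)-2-oxochroman-3-yl]-3-(2-hydroxy-4,6-dimethoxyphenyl)-3-(4-methoxyphenyl)-N-[(1S)-1-phenylethyl]propanamide | O=C1Oc2cc(OC)cc(OC)c2[C@H](c2ccc(OC)cc2)[C@H]1[C@H](C(=O)N[C@@H](C)c1ccccc1)[C@@H](c1c(O)cc(OC)cc1OC)c1ccc(OC)cc1 | intermediate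
9 | (2R,3R)-2-[(3S,4S)-5,7-dimethoxy-4-(4-methoxyphenyl)-2-oxochroman-3-yl]-3-(2,4-dimethoxy-5,6-dioxocyclohexa-1,3-dien-1-yl)-3-(4-methoxyphenyl)-N-[(1S)-1-phenylethyl]propanamide | O=C1Oc2cc(OC)cc(OC)c2[C@H](c2ccc(OC)cc2)[C@H]1[C@H](C(=O)N[C@@H](C)c1ccccc1)[C@@H](C1=C(OC)C=C(OC)C(=O)C1=O)c1ccc(OC)cc1 | intermediate
10 | (2R,3R)-2-[(3S,4S)-5,7-dimethoxy-4-(4-methoxyphenyl)-2-oxochroman-3-yl]-3-(4-methoxyphenyl)-N-[(1S)-1-phenylethyl]-3-(2,3,5-triacetoxy-4,6-dimethoxyphenyl)propanamide | O=C1Oc2cc(OC)cc(OC)c2[C@H](c2ccc(OC)cc2)[C@H]1[C@H](C(=O)N[C@@H](C)c1ccccc1)[C@@H](c1c(OC(C)=O)c(OC(C)=O)c(OC)c(OC(C)=O)c1OC)c1ccc(OC)cc1 | intermediate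
11 | (2R,3R)-2-[(3S,4S)-5,7-dimethoxy-4-(4-methoxyphenyl)-2-oxochroman-3-yl]-3-(4-methoxyphenyl)-N-[(1S)-1-phenylethyl]-3-(2,3,5-trihydroxy-4,6-dimethoxyphenyl)propanamide | O=C1Oc2cc(OC)cc(OC)c2[C@H](c2ccc(OC)cc2)[C@H]1[C@H](C(=O)N[C@@H](C)c1ccccc1)[C@@H](c1c(O)c(O)c(OC)c(O)c1OC)c1ccc(OC)cc1 | intermediate
12 | (3S,4S)-3-[(3R,4R)-6,8-dihydroxy-5,7-dimethoxy-4-(4-methoxyphenyl)-2-oxochroman-3-yl]-5,7-dimethoxy-4-(4-methoxyphenyl)chroman-2-one | O=C1Oc2cc(OC)cc(OC)c2[C@H](c2ccc(OC)cc2)[C@H]1[C@@H]1C(=O)Oc2c(O)c(OC)c(O)c(OC)c2[C@H]1c1ccc(OC)cc1 | intermediate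
13 | (3S,4S)-5,7-dimethoxy-4-(4-methoxyphenyl)-3-[(3R,4R)-5,6,7,8-tetramethoxy-4-(4-methoxyphenyl)-2-oxochroman-3-yl]chroman-2-one | O=C1Oc2cc(OC)cc(OC)c2[C@H](c2ccc(OC)cc2)[C@H]1[C@@H]1C(=O)Oc2c(OC)c(OC)c(OC)c(OC)c2[C@H]1c1ccc(OC)cc1 | intermediate
14 | dilithium bis-enolate of 13 (C2=C3 and C3′=C2′ enolates, C4 and C4′ unchanged) | [Li+].[Li+].[O-]C1Oc2cc(OC)cc(OC)c2[C@H](c2ccc(OC)cc2)C=1C1=C([O-])Oc2c(OC)c(OC)c(OC)c(OC)c2[C@H]1c1ccc(OC)cc1 | intermediate
15 | (3R,4S)-5,7-dimethoxy-4-(4-methoxyphenyl)-3-[(3S,4R)-5,6,7,8-tetramethoxy-4-(4-methoxyphenyl)-2-oxochroman-3-yl]chroman-2-one | O=C1Oc2cc(OC)cc(OC)c2[C@H](c2ccc(OC)cc2)[C@@H]1[C@H]1C(=O)Oc2c(OC)c(OC)c(OC)c(OC)c2[C@H]1c1ccc(OC)cc1 | intermediate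
16 | (3R,4S)-5,7-dihydroxy-4-(4-hydroxyphenyl)-3-[(3S,4R)-5,6,7,8-tetrahydroxy-4-(4-hydroxyphenyl)-2-oxochroman-3-yl]chroman-2-one | O=C1Oc2cc(O)cc(O)c2[C@H](c2ccc(O)cc2)[C@@H]1[C@H]1C(=O)Oc2c(O)c(O)c(O)c(O)c2[C@H]1c1ccc(O)cc1 | target

**Count and risks**

Total steps: 11. Longest linear sequence: 11 steps (1 or 2 to 16).

Steps most likely to fail:

1. Step 2 (the new method). The activated methide may lose the acidic C3 proton (elimination to a bis-benzylidene succinate) faster than the arene attacks, the weak C8–C8′ bond may redissociate, or the coupling may favour the racemic bis(quinone methide). Fallback with known chemistry, setting out from 2: 2 and commercial (E)-4-methoxycinnamic acid are heated in CF3CO2H (esterification and intramolecular hydroarylation in one pot) to racemic 5,7-dimethoxy-4-(4-methoxyphenyl)chroman-2-one F1. F1 is deprotonated with LiN(iPr)2 (THF, −78 °C) and the solution is treated with CuCl2, a known oxidative dimerisation of ester and lactone enolates, each new bond forming anti to the 4-aryl group. Union of a 4R with a 4S molecule gives the meso trans,trans dimer, which is 7, and the C2-symmetric dimer is separated. The route is rejoined at 7.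

2. Step 7. The o-quinone may tautomerise to a quinone methide through the doubly benzylic C4′–H (loss of that configuration), ring A may be C-acetylated, or methoxy may exchange for acetoxy. Fallback avoiding quinones, setting out from 8: N-bromosuccinimide (2 equiv, CH2Cl2, −78 °C) should brominate only the free phenol ring at C6′ and C8′ to give the 3,5-dibromo-2-hydroxy-4,6-dimethoxyphenyl amide F2. p-Toluenesulfonic acid in toluene at 90 °C then closes the lactone to the 6′,8′-dibromo bis-lactone F3. Miyaura borylation (bis(pinacolato)diboron, KOAc, Pd(OAc)2, 2-dicyclohexylphosphino-2′,6′-dimethoxybiphenyl, dioxane, 90 °C) gives the 6′,8′-bis(pinacolboronate) F4, and oxidation with NaBO3·4H2O in THF/H2O gives 12, where the route is rejoined.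

3. Step 10. The second deprotonation next to the first enolate may be incomplete, the enolate may fragment to a ketene by loss of aryloxide on warming, or facial selectivity of protonation may be insufficient at one ring. Fallback, setting out from 13: the centres are corrected one at a time through mono-enolates. LiN(SiMe3)2 (1.1 equiv, THF, −78 °C) followed by an AcOH quench gives the isomer with ring A cis and ring B trans F5 and the isomer with ring A trans and ring B cis F6. These are separated from recovered 13, and each is put through the same deprotonation and protonation to give 15, where the route is rejoined. Material protonated the wrong way is recycled.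

**Further compounds**

F1 | step 2 | racemic 5,7-dimethoxy-4-(4-methoxyphenyl)chroman-2-one | COc1ccc(cc1)C1CC(=O)Oc2cc(OC)cc(OC)c12
F2 | step 7 | (2R,3R)-3-(3,5-dibromo-2-hydroxy-4,6-dimethoxyphenyl) analogue of 8 (same configuration) | O=C1Oc2cc(OC)cc(OC)c2[C@H](c2ccc(OC)cc2)[C@H]1[C@H](C(=O)N[C@@H](C)c1ccccc1)[C@@H](c1c(O)c(Br)c(OC)c(Br)c1OC)c1ccc(OC)cc1
F3 | step 7 | 6′,8′-dibromo analogue of 12 (bromine in place of both hydroxyls, same configuration) | O=C1Oc2cc(OC)cc(OC)c2[C@H](c2ccc(OC)cc2)[C@H]1[C@@H]1C(=O)Oc2c(Br)c(OC)c(Br)c(OC)c2[C@H]1c1ccc(OC)cc1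
F4 | step 7 | 6′,8′-bis(4,4,5,5-tetramethyl-1,3,2-dioxaborolan-2-yl) analogue of 12 (same configuration) | O=C1Oc2cc(OC)cc(OC)c2[C@H](c2ccc(OC)cc2)[C@H]1[C@@H]1C(=O)Oc2c(B3OC(C)(C)C(C)(C)O3)c(OC)c(B3OC(C)(C)C(C)(C)O3)c(OC)c2[C@H]1c1ccc(OC)cc1
F5 | step 10 | (3R,4S)-5,7-dimethoxy-4-(4-methoxyphenyl)-3-[(3R,4R)-5,6,7,8-tetramethoxy-4-(4-methoxyphenyl)-2-oxochroman-3-yl]chroman-2-one (ring A cis, ring B trans) | O=C1Oc2cc(OC)cc(OC)c2[C@H](c2ccc(OC)cc2)[C@@H]1[C@@H]1C(=O)Oc2c(OC)c(OC)c(OC)c(OC)c2[C@H]1c1ccc(OC)cc1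
F6 | step 10 | (3S,4S)-5,7-dimethoxy-4-(4-methoxyphenyl)-3-[(3S,4R)-5,6,7,8-tetramethoxy-4-(4-methoxyphenyl)-2-oxochroman-3-yl]chroman-2-one (ring A trans, ring B cis) | O=C1Oc2cc(OC)cc(OC)c2[C@H](c2ccc(OC)cc2)[C@H]1[C@H]1C(=O)Oc2c(OC)c(OC)c(OC)c(OC)c2[C@H]1c1ccc(OC)cc1
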